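**Plan**
- Retrosynthesis: (a) cut the bond between the carbinol carbon C2' and its CH2CH2CH=CMe2 chain (acetyl group + homoprenyl Grignard reagent); (b) cut together the C3–C2 (CH2–CH) and O1–C7a bonds of the dihydrofuran, which leaves a 2-methylidene β-triketone and hydroxyacetone; (c) take the CH2, the two ring methyls and the isobutyryl group back to phloroglucinol.
- Enabling feature: furan C3 is a CH2 on C3a, the ring carbon between the C4 ketone and the enol-ether carbon C7a. C3a=CH2 is therefore an o-quinone-methide-like acceptor, and C7a is a masked ring ketone onto which the hydroxyl of the adduct closes with loss of water; C2, which carries O1, is the hydroxylated α-carbon of a ketone.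
- Helper: the methylidene triketone is stored as a phenylsulfonylmethyl compound, built by thionium alkylation and sulfur oxidation (steps 3–4); it is set free only in the key step, where the sulfone leaves as sulfinate.
- Ring order: arene, then the dearomatised gem-dimethyl carbocycle (steps 1–2), then the dihydrofuran (step 5); the chain is joined last (step 6).
- Stereochemistry: C2 (S) from a chiral primary-amine enamine in step 5; C2' (R) from 1,2-induction by C2 in a non-chelated Grignard addition in step 6.

Key step: step 5

Remark: the polyketone rings are tautomeric; each is written in one enol form, the target in the form of the given structure (benzofuran numbering O1, C2, C3, C3a, C4–C7, C7a).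

Step 1
Reactants: 1 phloroglucinol (benzene-1,3,5-triol); 2 isobutyryl chloride (2-methylpropanoyl chloride)
Product: 3 2-methyl-1-(2,4,6-trihydroxyphenyl)propan-1-one
Conditions: AlCl3 (4 equiv), PhNO2, rt to 60 °C; aq HCl
Reagents that add atoms: none
Why: Friedel–Crafts C-acylation of the threefold-symmetric, electron-rich arene can give only one regioisomer, and the acyl group deactivates the ring against a second acylation.

Step 2
Reactants: 3 2-methyl-1-(2,4,6-trihydroxyphenyl)propan-1-one
Product: 5 3,5-dihydroxy-6,6-dimethyl-4-(2-methylpropanoyl)cyclohexa-2,4-dien-1-one (dienol form of 2-isobutyryl-4,4-dimethylcyclohexane-1,3,5-trione), via C-methyl acylphloroglucinol 4 (not isolated)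
Conditions: NaOMe (3 equiv), MeI (2.5 equiv), MeOH, 0 °C to rt
Reagents that add atoms: iodomethane, CI
Why: Alkylative dearomatisation of an acylphloroglucinol, in which the ring carbon between two phenoxide oxygens is C-methylated twice by way of 4 and the resulting vinylogous acid anion is less nucleophilic, so that a limited amount of MeI should stop at the gem-dimethyl stage and leave one ring CH free.

Step 3
Reactants: 5 3,5-dihydroxy-6,6-dimethyl-4-(2-methylpropanoyl)cyclohexa-2,4-dien-1-one; 6 chloromethyl phenyl sulfide ([(chloromethyl)sulfanyl]benzene)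
Product: 7 3,5-dihydroxy-6,6-dimethyl-4-(2-methylpropanoyl)-2-[(phenylsulfanyl)methyl]cyclohexa-2,4-dien-1-one
Conditions: 6 (1.05 equiv), ZnBr2 (10 mol %), CH2Cl2, 0 °C to rt
Reagents that add atoms: none
Why: Lewis-acid-promoted phenylthiomethylation (thionium-ion alkylation of an enol, a Friedel–Crafts/Mannich-type substitution): ZnBr2 ionises 6 to PhS+=CH2, which the free ring CH of the fully enolised triketone attacks at carbon, any O-alkylated O,S-acetal re-ionises under the Lewis acid, and because the C–C bond is made by substitution and not by condensation with formaldehyde no methylidene triketone arises at this stage.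

Step 4
Reactants: 7 3,5-dihydroxy-6,6-dimethyl-4-(2-methylpropanoyl)-2-[(phenylsulfanyl)methyl]cyclohexa-2,4-dien-1-one
Product: 9 3,5-dihydroxy-6,6-dimethyl-4-(2-methylpropanoyl)-2-[(phenylsulfonyl)methyl]cyclohexa-2,4-dien-1-one, via sulfoxide 8 (not isolated)
Conditions: 30 % aq H2O2 (2.5 equiv), Na2WO4·2H2O (2 mol %), AcOH/MeOH, rt
Reagents that add atoms: hydrogen peroxide, OO
Why: Tungstate-catalysed peroxide oxidation of the sulfide through the sulfoxide 8 to the sulfone, chemoselective because sulfur is far more nucleophilic than the electron-poor, hydrogen-bonded enol double bonds, and run in an acidic medium so that no enolate forms and sulfinate is not yet lost.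

Step 5
Reactants: 9 3,5-dihydroxy-6,6-dimethyl-4-(2-methylpropanoyl)-2-[(phenylsulfonyl)methyl]cyclohexa-2,4-dien-1-one; 10 hydroxyacetone (1-hydroxypropan-2-one)
Product: 13 (2S)-2-acetyl-7-[(Z)-1-hydroxy-2-methylpropylidene]-5,5-dimethyl-2,3-dihydro-1-benzofuran-4,6(5H,7H)-dione, via methylidene triketone 11 (not isolated), via hydroxy ketone adduct 12 (not isolated)
Conditions: 10 (5 equiv), (1R,2R)-N1,N1-dimethylcyclohexane-1,2-diamine (20 mol %), CF3SO3H (20 mol %), NaHCO3 (1.0 equiv), CHCl3, 0 °C to rt; then polystyrene–SO3H resin (H+ form), 40 °C, same flask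
Reagents that add atoms: none
Why: Proposed new method: NaHCO3 releases the methylidene triketone 11 from 9 by E1cB loss of benzenesulfinate; the primary amine of the catalyst condenses with 10 to the hydrogen-bonded (Z)-enamine at the hydroxylated carbon, which adds to the exocyclic CH2 of 11 (new CH2–CH(OH) bond) and is hydrolysed to 12, and on acidification the secondary OH of 12 adds to the ring carbonyl lying between the CH2-bearing and the acyl-bearing carbons and water is lost (new O–C(sp2) bond). The closest known reaction types are primary-amine enamine Michael additions of hydroxyacetone to nitroalkenes, enamine alkylations with o-quinone methides released from sulfones, and the acid cyclodehydration of 2-(2-hydroxyalkyl)cyclohexane-1,3-diones to tetrahydrobenzofuranones; the cascade strings these elementary steps together on a 2-methylidene β-triketone, which has not been shown. The dihydrofuran closes by 5-exo-trig attack of O–H on the protonated ring carbonyl followed by irreversible dehydration to the vinylogous ester, whereas the competing six-membered hemiketal at the side-chain ketone forms reversibly and drains back through the open hydroxy ketone. The single new stereocentre C2 (S) is set in the C–C bond formation: the protonated NMe2 group of the (1R,2R)-diamine hydrogen-bonds a carbonyl of 11 and delivers its CH2 to the enamine face on its own side, which a model of the s-trans enamine predicts to be the face leading to S; the (1S,2S)-diamine is the remedy if the sense proves opposite. The step needs C- rather than O-alkylation of 10 and reaction at CH(OH) rather than CH3 (both secured by the enamine, which forms on the hydroxylated side), closure onto the carbonyl remote from CMe2 (the other is shielded by the quaternary carbon, as in enol ether formation from 4,4-dimethylcyclohexane-1,3-dione), and configurational integrity at C2 (mild acid, short contact).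

Step 6
Reactants: 13 (2S)-2-acetyl-7-[(Z)-1-hydroxy-2-methylpropylidene]-5,5-dimethyl-2,3-dihydro-1-benzofuran-4,6(5H,7H)-dione; 14 5-bromo-2-methylpent-2-ene
Product: 17 (2S)-2-[(2R)-2-hydroxy-6-methylhept-5-en-2-yl]-7-[(Z)-1-hydroxy-2-methylpropylidene]-5,5-dimethyl-2,3-dihydro-1-benzofuran-4,6(5H,7H)-dione (target), via Grignard reagent 15 (not isolated), via bromomagnesium salt 16 (not isolated)
Conditions: 14 (3.3 equiv), Mg, THF, rt; then 13, THF, −78 to −40 °C; aq NH4Cl
Reagents that add atoms: none
Why: Grignard addition to the methyl ketone through an open, non-chelated (Felkin–Anh) transition state, expected because O1 is a vinylogous ester oxygen and a poor ligand for magnesium: the C2–O1 bond lies antiperiplanar to the incoming homoprenyl group, which passes the C2 hydrogen and sets the carbinol centre as R, while the first equivalent of reagent turns the acidic enol into a magnesium enolate that protects the ring carbonyls.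

**Compound list**
1 | phloroglucinol (benzene-1,3,5-triol) | Oc1cc(O)cc(O)c1 | starting material
2 | isobutyryl chloride (2-methylpropanoyl chloride) | CC(C)C(Cl)=O | starting material
3 | 2-methyl-1-(2,4,6-trihydroxyphenyl)propan-1-one | CC(C)C(=O)c1c(O)cc(O)cc1O | intermediate
4 | 2-methyl-1-(2,4,6-trihydroxy-3-methylphenyl)propan-1-one (C-methyl acylphloroglucinol, not isolated) | CC(C)C(=O)c1c(O)cc(O)c(C)c1O | intermediate
5 | 3,5-dihydroxy-6,6-dimethyl-4-(2-methylpropanoyl)cyclohexa-2,4-dien-1-one | CC(C)C(=O)C1=C(O)C(C)(C)C(=O)C=C1O | intermediate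
6 | chloromethyl phenyl sulfide ([(chloromethyl)sulfanyl]benzene) | ClCSc1ccccc1 | starting material
7 | 3,5-dihydroxy-6,6-dimethyl-4-(2-methylpropanoyl)-2-[(phenylsulfanyl)methyl]cyclohexa-2,4-dien-1-one | CC(C)C(=O)C1=C(O)C(C)(C)C(=O)C(CSc2ccccc2)=C1O | intermediate
8 | 3,5-dihydroxy-6,6-dimethyl-4-(2-methylpropanoyl)-2-[(phenylsulfinyl)methyl]cyclohexa-2,4-dien-1-one (sulfoxide, racemic at sulfur, not isolated) | CC(C)C(=O)C1=C(O)C(C)(C)C(=O)C(CS(=O)c2ccccc2)=C1O | intermediate
9 | 3,5-dihydroxy-6,6-dimethyl-4-(2-methylpropanoyl)-2-[(phenylsulfonyl)methyl]cyclohexa-2,4-dien-1-one | CC(C)C(=O)C1=C(O)C(C)(C)C(=O)C(CS(=O)(=O)c2ccccc2)=C1O | intermediate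
10 | hydroxyacetone (1-hydroxypropan-2-one) | CC(=O)CO | starting material
11 | 3-hydroxy-4,4-dimethyl-6-methylidene-2-(2-methylpropanoyl)cyclohex-2-ene-1,5-dione (methylidene triketone, not isolated) | C=C1C(=O)C(C)(C)C(O)=C(C(=O)C(C)C)C1=O | intermediate
12 | (3S)-4-[2,4-dihydroxy-5,5-dimethyl-3-(2-methylpropanoyl)-6-oxocyclohexa-1,3-dien-1-yl]-3-hydroxybutan-2-one (not isolated) | CC(=O)[C@@H](O)CC1=C(O)C(C(=O)C(C)C)=C(O)C(C)(C)C1=O | intermediate
13 | (2S)-2-acetyl-7-[(Z)-1-hydroxy-2-methylpropylidene]-5,5-dimethyl-2,3-dihydro-1-benzofuran-4,6(5H,7H)-dione | CC(=O)[C@@H]1CC2=C(O1)/C(=C(/O)C(C)C)C(=O)C(C)(C)C2=O | intermediate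
14 | 5-bromo-2-methylpent-2-ene | CC(C)=CCCBr | starting material
15 | (4-methylpent-3-en-1-yl)magnesium bromide (not isolated) | CC(C)=CCC[Mg]Br | intermediate
16 | bis(bromomagnesium) salt of 17, C2' alkoxide and enolate (not isolated) | CC(C)=CCC[C@@](C)(O[Mg]Br)[C@@H]1CC2=C(O1)/C(=C(/O[Mg]Br)C(C)C)C(=O)C(C)(C)C2=O | intermediate
17 | (2S)-2-[(2R)-2-hydroxy-6-methylhept-5-en-2-yl]-7-[(Z)-1-hydroxy-2-methylpropylidene]-5,5-dimethyl-2,3-dihydro-1-benzofuran-4,6(5H,7H)-dione | CC(C)=CCC[C@@](C)(O)[C@@H]1CC2=C(O1)/C(=C(/O)C(C)C)C(=O)C(C)(C)C2=O | target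

Total step count: 6. Longest linear sequence: 6 steps (1 → 3 → 5 → 7 → 9 → 13 → 17).

**Steps most likely to fail**

Step 5. Several processes may defeat it.
- The released methylidene triketone may dimerise, or add hydroxyacetone through oxygen, faster than the enamine traps it.
- The primary amine may be tied up as a vinylogous amide on the isobutyryl triketone.
- Facial discrimination toward an unsubstituted CH2 terminus may be weak.
- The acid closure may take the carbonyl next to CMe2, or enolisation may erode C2.

The fallback uses known chemistry, sets out from 5 and comes back at 13; it takes C2 from the chiral pool instead of creating it. Opening of methyl (2S)-oxirane-2-carboxylate at its CH2 by the ring carbon of 5 (Et3N, LiClO4, MeCN, 60 °C) should give the hydroxy ester F1. Acid cyclodehydration (polystyrene–SO3H resin, CHCl3, 40 °C) should close it to the dihydrofuran ester F2 with the glycidate stereocentre untouched. CH3NHOCH3·HCl with (CH3)2CHMgCl should give the Weinreb amide F3, and CH3MgBr should convert it into 13.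

Step 6. The facial selectivity of the addition may be low or reversed if magnesium bridges the ketone oxygen and O1. Deprotonation of the acidic C2–H may also compete with addition and erode C2.

The fallback sets out from 9 and 14 and comes back at 16; it exchanges the roles of the two carbon substituents so that the chelated pathway becomes the productive one. Bromide 14 is converted into reagent 15 as in step 6; 15 with 2-[(tert-butyldimethylsilyl)oxy]-N-methoxy-N-methylacetamide should give the silyloxy ketone F4, and HF·pyridine the hydroxy ketone F5. F5 is taken with 9 through the conditions of step 5, by way of the adduct F6, to the homoprenyl ketone F7. CH3MgBr in CH2Cl2/Et2O at −78 °C, conditions that favour the five-membered magnesium chelate, should then deliver methyl past the C2 hydrogen to give 16 and, after NH4Cl, 17. Because the chelated and the open transition states lead to opposite carbinol configurations, one of the two orders of introduction suits whichever mode the 2-acyl dihydrofuran prefers.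

Step 3. The thionium ion may be taken up at oxygen instead of carbon, a second alkylation may occur at the same ring carbon, or the chelating triketone may bind ZnBr2 and stall the ionisation.

The fallback sets out from 5 and comes back at 11 inside step 5; it replaces the sulfone store by an amine store made by a Mannich reaction. Compound 5 with dimethylmethylideneammonium iodide, [(CH3)2N=CH2]I, and Et3N in CH2Cl2 should give the Mannich base F8, an inner salt of ammonium and enolate. Used in step 5 in place of 9 and without NaHCO3, F8 should release 11 on gentle warming by loss of dimethylamine, which the acidic triketone products hold as the ammonium salt.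

**Further compounds**
F1 | step 5 | methyl (2S)-3-[2,4-dihydroxy-5,5-dimethyl-3-(2-methylpropanoyl)-6-oxocyclohexa-1,3-dien-1-yl]-2-hydroxypropanoate | COC(=O)[C@@H](O)CC1=C(O)C(C(=O)C(C)C)=C(O)C(C)(C)C1=O
F2 | step 5 | methyl (2S)-7-[(Z)-1-hydroxy-2-methylpropylidene]-5,5-dimethyl-4,6-dioxo-2,3,4,5,6,7-hexahydro-1-benzofuran-2-carboxylate | COC(=O)[C@@H]1CC2=C(O1)/C(=C(/O)C(C)C)C(=O)C(C)(C)C2=O
F3 | step 5 | (2S)-7-[(Z)-1-hydroxy-2-methylpropylidene]-N-methoxy-N,5,5-trimethyl-4,6-dioxo-2,3,4,5,6,7-hexahydro-1-benzofuran-2-carboxamide | CON(C)C(=O)[C@@H]1CC2=C(O1)/C(=C(/O)C(C)C)C(=O)C(C)(C)C2=O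
F4 | step 6 | 1-[(tert-butyldimethylsilyl)oxy]-6-methylhept-5-en-2-one | CC(C)=CCCC(=O)CO[Si](C)(C)C(C)(C)C
F5 | step 6 | 1-hydroxy-6-methylhept-5-en-2-one | CC(C)=CCCC(=O)CO
F6 | step 6 | (2S)-1-[2,4-dihydroxy-5,5-dimethyl-3-(2-methylpropanoyl)-6-oxocyclohexa-1,3-dien-1-yl]-2-hydroxy-7-methyloct-6-en-3-one | CC(C)=CCCC(=O)[C@@H](O)CC1=C(O)C(C(=O)C(C)C)=C(O)C(C)(C)C1=O
F7 | step 6 | (2S)-7-[(Z)-1-hydroxy-2-methylpropylidene]-5,5-dimethyl-2-(5-methylhex-4-enoyl)-2,3-dihydro-1-benzofuran-4,6(5H,7H)-dione | CC(C)=CCCC(=O)[C@@H]1CC2=C(O1)/C(=C(/O)C(C)C)C(=O)C(C)(C)C2=O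
F8 | step 3 | 2-[(dimethylamino)methyl]-3,5-dihydroxy-6,6-dimethyl-4-(2-methylpropanoyl)cyclohexa-2,4-dien-1-one | CC(C)C(=O)C1=C(O)C(C)(C)C(=O)C(CN(C)C)=C1O
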